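## Retrosynthetic overview
1. Avoided: Cope rearrangement of a germacranolide (onopordopicrin type) and carvone/santonin ring editing. All carbons are assembled acyclically instead, and the single ring is closed late.
2. 21 ⇐ 19 by desilylation and C15–H allylic hydroxylation. 19 ⇐ 18 by C6–C7 ring closure, an intramolecular Hosomi–Sakurai reaction of a 2-carbomethoxy-allylsilane on an aldehyde. This sets C6 and C7 and unveils the open hydroxy-acrylate with the 8-O-ester already in place.
3. 18 ⇐ aldehyde 7. C8–O comes from D-proline α-aminoxylation, C7=C11 from an in-situ HWE with silylmethyl phosphonate 10, and the side chain from acylation with acid 16.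
4. 7 ⇐ acid 4 ⇐ ester 3. An enantioselective boron-dienolate Ireland–Claisen makes C5–C10, the quaternary centre, the vinyl group and the isopropenyl group in one step.
5. Ring order: there is only one ring (the cyclohexane), formed in step 13 of 15.

Position labels (elemane numbering): C10 = quaternary C (Me, vinyl); C5 = CH bearing the propenyl unit; C6 = CHOH; C7 = CH bearing the acrylate; C8 = CH–O-acyl; C9 = CH2.

Assumption: the (R,R)-diazaborolidine controller is taken to give the (2S,3S)-acid 4. I could not confirm this sense of induction, so it must be checked on the first run, and the equally available (S,S)-controller is used if it is opposite.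

## Route

**Step 1**
Reactants: 1 geraniol; 2 3-methylbut-3-enoic acid
Product: 3 geranyl 3-methylbut-3-enoate
Conditions: EDC·HCl, DMAP (5 mol %), CH2Cl2, 0 °C
Reagents that add atoms: none (all atoms come from 1 and 2)
Why: Steglich-type esterification of a primary allylic alcohol, where little DMAP at 0 °C keeps the β,γ-olefin out of conjugation and no stereocentre is formed.

**Step 2**
Reactants: 3
Product: 4 (2S,3S)-3,7-dimethyl-2-(prop-1-en-2-yl)-3-vinyloct-6-enoic acid
Conditions: (R,R)-2-bromo-4,5-diphenyl-1,3-bis[3,5-(CF3)2C6H3SO2]-1,3,2-diazaborolidine (1.3 equiv), Et3N, toluene–hexane, −78 °C; then −20 → 4 °C, several days; aq. acid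
Reagents that add atoms: none
Why: Enantioselective boron Ireland–Claisen rearrangement, in which soft enolisation of the doubly activated C5–H gives the E(O) dienolate (C4 group trans to the bulky O–B), the chair TS with the E-geranyl olefin places isopropenyl (C5) and methyl (C10) syn, and the C2-symmetric bis-sulfonamide blocks one face to set the absolute configuration of both centres.

**Step 3**
Reactants: 4
Product: 5 (2S,3S)-3,7-dimethyl-2-(prop-1-en-2-yl)-3-vinyloct-6-en-1-ol
Conditions: LiAlH4, Et2O, 0 °C → reflux
Reagents that add atoms: none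
Why: Hydride reduction of the acid, where the isolated olefins are inert and the carboxylate salt cannot epimerise at C5.

**Step 4**
Reactants: 5
Product: 6 triethylsilyl ether of 5
Conditions: TESCl, imidazole, CH2Cl2, 0 °C
Reagents that add atoms: chlorotriethylsilane, CC[Si](Cl)(CC)CC
Why: Standard silylation, with TES chosen because a primary TES ether can later be oxidised directly in the presence of TBS.

**Step 5**
Reactants: 6
Product: 7 (4S,5S)-4,6-dimethyl-5-[(triethylsilyloxy)methyl]-4-vinylhept-6-enal
Conditions: O3 (1.0 equiv, Sudan Red 7B end-point), CH2Cl2–pyridine, −78 °C; Me2S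
Reagents that add atoms: ozone, [O-][O+]=O
Why: Chemoselective ozonolysis, in which the unhindered, electron-rich trisubstituted olefin reacts before the shielded 1,1-disubstituted and neopentyl vinyl olefins (compare the ring-olefin selectivity in limonene), acetone is lost and the stereocentres are untouched.

**Step 6**
Reactants: 8 trimethyl phosphonoacetate; 9 (iodomethyl)trimethylsilane
Product: 10 methyl 2-(dimethoxyphosphoryl)-3-(trimethylsilyl)propanoate
Conditions: NaH, DME, 0 → 70 °C
Reagents that add atoms: none (all atoms come from 8 and 9)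
Why: SN2 alkylation of the stabilised phosphonate anion at an unhindered α-silyl iodide.

**Step 7**
Reactants: 7; 11 nitrosobenzene; 10
Product: 12 methyl (2Z,4S,6S,7S)-4-(anilinooxy)-6,8-dimethyl-7-[(triethylsilyloxy)methyl]-2-[(trimethylsilyl)methyl]-6-vinylnona-2,8-dienoate (CO2Me trans to C8)
Conditions: D-proline (20 mol %), MeCN, −20 °C; then 10, LiCl, DBU, 0 °C
Reagents that add atoms: nitrosobenzene 11, O=Nc1ccccc1; phosphonate 10, COC(=O)C(C[Si](C)(C)C)P(=O)(OC)OC
Why: Enamine α-aminoxylation (O-selective nitroso aldol through the Houk–List TS, where L-proline gives R so D-proline gives 8S under catalyst control), followed by an in-situ Masamune–Roush HWE that traps the labile α-oxy aldehyde as the thermodynamic enoate.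

**Step 8**
Reactants: 12
Product: 13 the corresponding (4S)-4-hydroxy enoate
Conditions: Cu(OAc)2·H2O (30 mol %), EtOH, rt
Reagents that add atoms: none
Why: Cu(II)-catalysed N–O cleavage that tolerates the enoate, allylsilane and TES ether, and because the OH is trans to CO2Me across the olefin no butenolide can form (any minor geometric isomer lactonises and is removed here).

**Step 9**
Reactants: 14 methyl 2-(hydroxymethyl)acrylate
Product: 15 methyl 2-[(tert-butyldimethylsilyloxy)methyl]acrylate
Conditions: TBSCl, imidazole, CH2Cl2, 0 °C → rt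
Reagents that add atoms: tert-butyldimethylsilyl chloride, CC(C)(C)[Si](C)(C)Cl
Why: Routine silylation of a primary allylic alcohol.

**Step 10**
Reactants: 15
Product: 16 2-[(tert-butyldimethylsilyloxy)methyl]acrylic acid
Conditions: LiOH, THF–H2O, 0 °C → rt; pH 4 work-up
Reagents that add atoms: lithium hydroxide/water, [Li+].[OH-]
Why: BAc2 saponification, in which the TBS ether and the α-substituted acrylate survive cold aqueous LiOH.

**Step 11**
Reactants: 13; 16
Product: 17 the 4-O-{2-[(TBSO)methyl]acryloyl} ester of 13
Conditions: 2,4,6-Cl3C6H2COCl, Et3N, toluene; then 13, DMAP, 0 °C → rt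
Reagents that add atoms: none (all atoms come from 13 and 16)
Why: Yamaguchi esterification of the only free hydroxyl, where C–O is not broken so 8S is retained.

**Step 12**
Reactants: 17
Product: 18 methyl (2Z,4S,6S,7S)-4-{2-[(TBSO)methyl]acryloyloxy}-7-formyl-6,8-dimethyl-2-[(trimethylsilyl)methyl]-6-vinylnona-2,8-dienoate (used crude)
Conditions: (COCl)2, DMSO, CH2Cl2, −78 → −40 °C; i-Pr2NEt, −78 → −20 °C
Reagents that add atoms: none
Why: Swern oxidation acting directly on a primary TES ether (chlorosulfonium-induced desilylation then oxidation) while the TBS ether is untouched, and the cold hindered base avoids epimerisation or conjugation at C5.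

**Step 13**
Reactants: 18
Product: 19 methyl 6α-hydroxy-8α-{2-[(TBSO)methyl]acryloyloxy}elema-1,3,11(13)-trien-12-oate (H5α, H6β, H7α, H8β, 10β-Me)
Conditions: BF3·OEt2 (2–3 equiv), 2,6-di-tert-butylpyridine, CH2Cl2, −78 → −40 °C; aq. NaHCO3
Reagents that add atoms: none
Why: Intramolecular Hosomi–Sakurai (SE2′) addition of a β-carbomethoxy-allylsilane to the activated aldehyde through a chair TS with isopropenyl, vinyl and O-acyl equatorial (H8 lies in the olefin plane by A1,3 strain, and an axial C6–O would be 1,3-diaxial to the C10 methyl), so C6–O and C7–C11 emerge equatorial (6R,7S) and loss of Me3Si unveils the methyl acrylate.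

**Step 14**
Reactants: 19
Product: 20 the 15-hydroxy derivative of 19
Conditions: SeO2 (0.5 equiv), t-BuOOH, CH2Cl2, 0 °C → rt (any enal returned with NaBH4/CeCl3, MeOH, −40 °C)
Reagents that add atoms: selenium dioxide, O=[Se]=O (terminal oxidant tert-butyl hydroperoxide, CC(C)(C)OO)
Why: Riley allylic hydroxylation (ene then [2,3]), selective because isopropenyl is the only electron-rich olefin with allylic C–H (the vinyl has none and both acrylates are deactivated) and CH3 reacts before the hindered C5–H.

**Step 15**
Reactants: 20
Product: 21 elemacarmanin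
Conditions: HF·pyridine, pyridine, THF, 0 °C → rt
Reagents that add atoms: none
Why: Buffered fluoride desilylation of the primary allylic TBS ether, mild enough to avoid O8→O6 acyl migration and 6,12-lactonisation.

## Compound list
1 | geraniol | CC(C)=CCC/C(C)=C/CO | starting material
2 | 3-methylbut-3-enoic acid | C=C(C)CC(=O)O | starting material
3 | geranyl 3-methylbut-3-enoate | C=C(C)CC(=O)OC/C=C(\C)CCC=C(C)C | intermediate
4 | (2S,3S)-3,7-dimethyl-2-(prop-1-en-2-yl)-3-vinyloct-6-enoic acid | C=C[C@](C)(CCC=C(C)C)[C@H](C(C)=C)C(=O)O | intermediate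
5 | (2S,3S)-3,7-dimethyl-2-(prop-1-en-2-yl)-3-vinyloct-6-en-1-ol | C=C[C@](C)(CCC=C(C)C)[C@H](C(C)=C)CO | intermediate
6 | TES ether of 5 | C=C[C@](C)(CCC=C(C)C)[C@H](C(C)=C)CO[Si](CC)(CC)CC | intermediate
7 | (4S,5S)-4,6-dimethyl-5-[(triethylsilyloxy)methyl]-4-vinylhept-6-enal | C=C[C@](C)(CCC=O)[C@H](C(C)=C)CO[Si](CC)(CC)CC | intermediate
8 | trimethyl phosphonoacetate | COC(=O)CP(=O)(OC)OC | starting material
9 | (iodomethyl)trimethylsilane | C[Si](C)(C)CI | starting material
10 | methyl 2-(dimethoxyphosphoryl)-3-(trimethylsilyl)propanoate | COC(=O)C(C[Si](C)(C)C)P(=O)(OC)OC | intermediate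
11 | nitrosobenzene | O=Nc1ccccc1 | starting material
12 | (2Z,4S,6S,7S)-4-anilinooxy allylsilane enoate | C=C[C@](C)(C[C@H](ONc1ccccc1)/C=C(\C[Si](C)(C)C)C(=O)OC)[C@H](C(C)=C)CO[Si](CC)(CC)CC | intermediate
13 | (2Z,4S,6S,7S)-4-hydroxy allylsilane enoate | C=C[C@](C)(C[C@H](O)/C=C(\C[Si](C)(C)C)C(=O)OC)[C@H](C(C)=C)CO[Si](CC)(CC)CC | intermediate
14 | methyl 2-(hydroxymethyl)acrylate | C=C(CO)C(=O)OC | starting material
15 | methyl 2-[(TBSO)methyl]acrylate | C=C(CO[Si](C)(C)C(C)(C)C)C(=O)OC | intermediate
16 | 2-[(TBSO)methyl]acrylic acid | C=C(CO[Si](C)(C)C(C)(C)C)C(=O)O | intermediate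
17 | 8-O-acylated TES ether | C=C[C@](C)(C[C@H](OC(=O)C(=C)CO[Si](C)(C)C(C)(C)C)/C=C(\C[Si](C)(C)C)C(=O)OC)[C@H](C(C)=C)CO[Si](CC)(CC)CC | intermediate
18 | aldehyde–allylsilane | C=C[C@](C)(C[C@H](OC(=O)C(=C)CO[Si](C)(C)C(C)(C)C)/C=C(\C[Si](C)(C)C)C(=O)OC)[C@H](C(C)=C)C=O | intermediate
19 | 6α-hydroxy-8α-acyloxy-elematrienoate (15-deoxy, TBS) | C=C[C@]1(C)C[C@H](OC(=O)C(=C)CO[Si](C)(C)C(C)(C)C)[C@@H](C(=C)C(=O)OC)[C@H](O)[C@H]1C(C)=C | intermediate
20 | 15-hydroxy derivative of 19 (TBS) | C=C[C@]1(C)C[C@H](OC(=O)C(=C)CO[Si](C)(C)C(C)(C)C)[C@@H](C(=C)C(=O)OC)[C@H](O)[C@H]1C(=C)CO | intermediate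
21 | elemacarmanin, (5R,6R,7S,8S,10S) | C=C[C@]1(C)C[C@H](OC(=O)C(=C)CO)[C@@H](C(=C)C(=O)OC)[C@H](O)[C@H]1C(=C)CO | target

## Step count and weak points
Total steps: 15. Longest linear sequence: 12 (steps 1–5, 7, 8, 11–15).

The three steps most likely to fail:

1. **Step 13 (ring closure).**
   - Risks: the allylsilane is ester-deactivated, BF3 could trigger desilylative 1,4-loss of the C8 carboxylate, and C5 could epimerise.
   - Fallback: change both the nucleophile and the order of events.
     - Carry O8 as a TBS ether.
     - Build C7=C11 as the (Z)-2-(bromomethyl)enoate, by a Morita–Baylis–Hillman reaction and then SN2′ bromination.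
     - Close the ring by intramolecular Nozaki–Hiyama (CrCl2) allylation through a closed Zimmerman–Traxler TS.
     - Acylate the less hindered 8-OH of the resulting 6,8-diol.
2. **Step 2 (asymmetric Claisen).**
   - Risks: the dienolate geometry, chair/boat leakage, and the sense or level of induction are all uncertain.
   - Fallback: give up reagent control. Run the ordinary LDA/TMSCl silyl ketene acetal Ireland–Claisen (racemic; if the lithium dienolate forms with Z(O) geometry, use neryl rather than geranyl ester to keep the same relative configuration). Then obtain the enantiomer by resolving acid 4 as a diastereomeric amine salt or pantolactone ester, or by separating the diastereomers created by the D-proline step at 13.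
3. **Step 7 (tandem aminoxylation/HWE with an α-branched phosphonate).**
   - Risk: the α-oxy aldehyde may decompose before the slow olefination takes place.
   - Fallback: take C8–O from the chiral pool.
     - React (S)-glycidyl TBS ether with lithium acetylide and protect the resulting alcohol.
     - Zr-catalysed carboalumination and HCHO quench then give an 8-oxygenated geraniol surrogate.
     - Carry this surrogate through steps 1–4, using the diazaborolidine of whichever handedness this substrate requires to set C5 and C10 as in the target.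
     - Oxidise the primary C7–OH and olefinate with 10 under standard NaH conditions.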